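**Strategy.** The carbocycle (C4a, C5, C6, C7, C8, C8a; chromone numbering) is disconnected at C4a–C5 and C6–C7. This removes C5–C6 as vinylene carbonate and leaves a γ-pyranone whose ring double bond C4a=C8a is extended by an (E)-acyloxyvinyl group C8=C7. The key step is a Diels–Alder reaction of this diene: it forms both bonds and the all-cis oxygen array at C5, C6 and C7 in one operation and gives a non-aromatic adduct (enol ether C8=C8a, sp3 C4a). Chlorination at C8 then restores the pyranone and sets the fourth stereocentre. The precursor is a dienyl ester of (S)-O-methylmandelic acid, which doubles as resolving group.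

Key step: step 6

Remark on numbering and configuration: chromone numbering is used throughout (O1, C2, C3, C4, C4a, C5, C6, C7, C8, C8a); the target is read as (5S,6S,7S,8R), with the hydroxyls at C5, C6 and C7 mutually cis and the chlorine at C8 trans to the C7 hydroxyl.

Assumption: the sense of face selection by the (S)-O-methylmandelate is not secure; the (S) acid is drawn, both endo adducts are expected, the wanted one is isolated as a diastereomer after step 7, and the (R) acid would be taken if it proved to be the matched one.

Step 1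
Reactants: 1 isovanillin
Product: 2 3-(tert-butyldimethylsilyloxy)-4-methoxybenzaldehyde
Conditions: TBSCl, imidazole, DMF, rt
Reagents that add atoms: tert-butyldimethylsilyl chloride, CC(C)(C)[Si](C)(C)Cl
Why: Imidazole-assisted silyl ether formation masks the only acidic OH before the two lithium amide steps.

Step 2
Reactants: 2 3-(tert-butyldimethylsilyloxy)-4-methoxybenzaldehyde
Product: 3 [3-(tert-butyldimethylsilyloxy)-4-methoxyphenyl]methanol
Conditions: NaBH4, MeOH, 0 °C
Reagents that add atoms: none
Why: Hydride reduction of the aldehyde is chemoselective and should leave the aryl silyl ether intact at 0 °C.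

Step 3
Reactants: 3 [3-(tert-butyldimethylsilyloxy)-4-methoxyphenyl]methanol
Product: 4 4-(bromomethyl)-2-(tert-butyldimethylsilyloxy)-1-methoxybenzene
Conditions: CBr4, PPh3, CH2Cl2, 0 °C
Reagents that add atoms: carbon tetrabromide, BrC(Br)(Br)Br
Why: The Appel reaction converts the benzylic alcohol into the bromide under neutral conditions that spare the aryl silyl ether.

Step 4
Reactants: 5 2,6-dimethyl-4H-pyran-4-one; 4 4-(bromomethyl)-2-(tert-butyldimethylsilyloxy)-1-methoxybenzene
Product: 6 2-{2-[3-(tert-butyldimethylsilyloxy)-4-methoxyphenyl]ethyl}-6-methyl-4H-pyran-4-one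
Conditions: 5 (2 equiv), LiN(SiMe3)2 (2 equiv), THF, −78 °C; then 4, −78 to −20 °C
Reagents that add atoms: none
Why: Lateral (vinylogous) deprotonation of one methyl group of the symmetric γ-pyranone gives a dienolate that should be alkylated at the exocyclic carbon by the benzyl bromide, with excess 5 limiting double alkylation.

Step 5
Reactants: 6 2-{2-[3-(tert-butyldimethylsilyloxy)-4-methoxyphenyl]ethyl}-6-methyl-4H-pyran-4-one; 7 (S)-2-methoxy-2-phenylacetic acid
Product: 9 (E)-dienyl (S)-O-methylmandelate, via lithium (E)-enolate 8 (not isolated)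
Conditions: LiN(SiMe3)2 (2.2 equiv), THF, −78 °C; HCO2Et, −78 to −30 °C; then acid chloride from 7 [(COCl)2, cat. DMF, CH2Cl2, 0 °C, evaporated] (2.2 equiv), −78 to 0 °C
Reagents that add atoms: ethyl formate, CCOC=O; (S)-2-methoxy-2-phenylacetyl chloride (made from 7), CO[C@H](C(=O)Cl)c1ccccc1
Why: Crossed Claisen formylation of the laterally lithiated methyl group (kinetically preferred over the more hindered ring-bound CH2 of the phenethyl chain) gives the delocalised enolate 8, whose O-acylation should deliver the more stable E enol ester; the second equivalent of acid chloride is consumed by the lithium ethoxide released.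

Step 6
Reactants: 9 (E)-dienyl (S)-O-methylmandelate; 10 vinylene carbonate
Product: 11 endo cycloadduct (4aR,5S,6R,7R), carried on together with its endo diastereomer of the opposite ring series
Conditions: 10 (10 equiv), CH2Cl2, BHT (cat.), 13 kbar, 60 °C; excess 10 removed in vacuo, crude used at once
Reagents that add atoms: none
Why: Pressure-accelerated Diels–Alder reaction: the s-cis diene C7=C8–C8a=C4a of 9, made of the enol ester double bond and the adjoining double bond of the γ-pyranone ring, adds suprafacially to C5=C6 of 10 in one concerted, asynchronous event, so C4a–C5 and C6–C7 form together. The closest known reactions are the cycloadditions of 2-vinyl- and 2-styrylchromones through the same ring double bond and of 1-acyloxybutadienes with vinylene carbonate. The only ring closed is the six-membered carbocycle C4a–C5–C6–C7–C8–C8a, by [4+2] cycloaddition; the pyranone ring loses its C4a=C8a bond and becomes the enol ether C8=C8a with a new H4a. C5 and C6 are cis because the cis geometry of 10 is kept; C7–O is cis to both because the E enol ester holds its oxygen on the outside of the diene and the carbonate ring adds endo; C4a, with C4 likewise outside, gets its hydrogen anti to the three oxygens and is erased in step 7. The absolute sense at C5, C6 and C7 depends on which diene face reacts: the phenyl group of the (S)-O-methylmandelate is expected to shield one face only moderately, so both endo adducts are taken on and parted as diastereomers after step 7. Pressure is used instead of heat so that the enol ester, the auxiliary bias and the acid- and base-sensitive adduct survive, and no regiochemistry arises because 10 is symmetric.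

Step 7
Reactants: 11 endo cycloadduct
Product: 12 (5S,6S,7S,8R)-8-chloro 5,6-carbonate 7-[(S)-O-methylmandelate] 3′-O-TBS derivative of the target
Conditions: NCS (1.05 equiv), CH2Cl2, −40 to 0 °C; chromatographic separation of the two diastereomers
Reagents that add atoms: N-chlorosuccinimide, O=C1CCC(=O)N1Cl
Why: Electrophilic chlorination of the enol ether C8=C8a at C8 followed by loss of H4a from the oxocarbenium ion re-forms the γ-pyranone; Cl+ should arrive anti to the C7 acyloxy group and the cis-fused carbonate, which sets C8 trans to the C7 oxygen.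

Step 8
Reactants: 12 8-chloro carbonate mandelate silyl ether
Product: 14 CNP0362174.1, via 7,8-epoxide 13 (not isolated)
Conditions: K2CO3, MeOH, 0 °C to rt; evaporate; then HCl (4 M in dioxane), THF, 0 °C
Reagents that add atoms: hydrogen chloride, Cl
Why: Base-catalysed methanolysis removes the mandelate, the cyclic carbonate and the aryl silyl ether, the C7 alkoxide then closes onto C8 with loss of the trans chloride, and HCl reopens the epoxide at the pyranone-activated C8 with inversion, so the trans chlorohydrin returns with the original configuration and any chlorohydrin that never closed is already the target.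

**Compound list**

1 | isovanillin (3-hydroxy-4-methoxybenzaldehyde) | COc1ccc(C=O)cc1O | starting material
2 | 3-(tert-butyldimethylsilyloxy)-4-methoxybenzaldehyde | COc1ccc(C=O)cc1O[Si](C)(C)C(C)(C)C | intermediate
3 | [3-(tert-butyldimethylsilyloxy)-4-methoxyphenyl]methanol | COc1ccc(CO)cc1O[Si](C)(C)C(C)(C)C | intermediate
4 | 4-(bromomethyl)-2-(tert-butyldimethylsilyloxy)-1-methoxybenzene | COc1ccc(CBr)cc1O[Si](C)(C)C(C)(C)C | intermediate
5 | 2,6-dimethyl-4H-pyran-4-one | Cc1cc(=O)cc(C)o1 | starting material
6 | 2-{2-[3-(tert-butyldimethylsilyloxy)-4-methoxyphenyl]ethyl}-6-methyl-4H-pyran-4-one | COc1ccc(CCc2cc(=O)cc(C)o2)cc1O[Si](C)(C)C(C)(C)C | intermediate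
7 | (S)-2-methoxy-2-phenylacetic acid ((S)-O-methylmandelic acid) | CO[C@H](C(=O)O)c1ccccc1 | starting material
8 | lithium (E)-2-(6-{2-[3-(tert-butyldimethylsilyloxy)-4-methoxyphenyl]ethyl}-4-oxo-4H-pyran-2-yl)ethen-1-olate (not isolated) | COc1ccc(CCc2cc(=O)cc(/C=C/[O-])o2)cc1O[Si](C)(C)C(C)(C)C.[Li+] | intermediate
9 | (E)-2-(6-{2-[3-(tert-butyldimethylsilyloxy)-4-methoxyphenyl]ethyl}-4-oxo-4H-pyran-2-yl)ethenyl (S)-2-methoxy-2-phenylacetate | COc1ccc(CCc2cc(=O)cc(/C=C/OC(=O)[C@@H](OC)c3ccccc3)o2)cc1O[Si](C)(C)C(C)(C)C | intermediate
10 | vinylene carbonate (1,3-dioxol-2-one) | O=C1OC=CO1 | starting material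
11 | (4aR,5S,6R,7R)-2-{2-[3-(tert-butyldimethylsilyloxy)-4-methoxyphenyl]ethyl}-5,6,7-trihydroxy-4a,5,6,7-tetrahydro-4H-chromen-4-one 5,6-carbonate 7-[(S)-2-methoxy-2-phenylacetate]; C8=C8a enol ether, the three oxygens cis, H4a anti to them | COc1ccc(CCC2=CC(=O)[C@H]3C(O2)=C[C@@H](OC(=O)[C@@H](OC)c4ccccc4)[C@@H](OC(=O)O5)[C@H]35)cc1O[Si](C)(C)C(C)(C)C | intermediate
12 | (5S,6S,7S,8R)-8-chloro-2-{2-[3-(tert-butyldimethylsilyloxy)-4-methoxyphenyl]ethyl}-5,6,7-trihydroxy-5,6,7,8-tetrahydro-4H-chromen-4-one 5,6-carbonate 7-[(S)-2-methoxy-2-phenylacetate]; Cl trans to O7 | COc1ccc(CCc2cc(=O)c3c(o2)[C@H](Cl)[C@@H](OC(=O)[C@@H](OC)c4ccccc4)[C@@H](OC(=O)O5)[C@H]35)cc1O[Si](C)(C)C(C)(C)C | intermediate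
13 | (5S,6S,7S,8S)-7,8-epoxy-5,6-dihydroxy-2-[2-(3-hydroxy-4-methoxyphenyl)ethyl]-5,6,7,8-tetrahydro-4H-chromen-4-one; epoxide oxygen cis to both hydroxyls (not isolated) | COc1ccc(CCc2cc(=O)c3c(o2)[C@H]4O[C@H]4[C@@H](O)[C@H]3O)cc1O | intermediate
14 | (5S,6S,7S,8R)-8-chloro-5,6,7-trihydroxy-2-[2-(3-hydroxy-4-methoxyphenyl)ethyl]-5,6,7,8-tetrahydro-4H-chromen-4-one (CNP0362174.1) | COc1ccc(CCc2cc(=O)c3c(o2)[C@H](Cl)[C@@H](O)[C@@H](O)[C@H]3O)cc1O | target

**Step count.** Total: 8 steps. Longest linear sequence: 8 steps (1 to 14).

**Steps most likely to fail**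

Step 6. The acyloxy-substituted, carbonyl-conjugated diene may react too slowly with the sluggish dienophile, the enol ester may degrade first, and the ester auxiliary may give little face discrimination. The fallback sets out from 6 and comes back at 12. Formylation as in step 5 with trapping of enolate 8 by Et3SiCl should give the more electron-rich (E)-triethylsilyl dienol ether F1. Cycloaddition with 10 (toluene, 130 °C, or under pressure) should give the racemic all-cis cycloadduct F2, and NCS as in step 7 the racemic 8-chloro 7-triethylsilyl ether F3. PPTS in MeOH should cleave the secondary silyl ether only, leaving the aryl silyl ether, to give the racemic 7-alcohol F4. Esterification with 7 (DCC, DMAP, CH2Cl2) then gives 12 and its diastereomer, which are separated. The auxiliary here serves only as a resolving group, introduced after the ring is made.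

Step 7. Prototropic re-aromatisation of 11 (H4a to C8) or 1,4-elimination of the mandelic acid may outrun chlorination, and NCS may be slow on an enol ether whose oxygen is part of a vinylogous ester. The fallback sets out from 11 and comes back at 12. The adduct is isomerised on purpose (cat. Et3N, CH2Cl2, 0 °C) to the stable 8-unsubstituted pyranone F5, whose diastereomers can be separated at this point. TBSOTf and Et3N at −78 °C should silylate O4 and remove H8 to give the cross-conjugated 4-silyloxy-2H-pyran F6. NCS then chlorinates C8 anti to the C7 ester with loss of the silyl group and gives 12 (γ-halogenation of a silyl dienol ether).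

Step 5. Deprotonation may compete at the ring-bound CH2 of the phenethyl chain, O-acylation may give E/Z mixtures, and the acid chloride may partly racemise in the presence of amide base. The fallback sets out from 6 and comes back at 9. Condensation with N,N-dimethylformamide dimethyl acetal (N-methylimidazole, 100 °C) should take place only at the methyl group and give the (E)-enamine F7; the aryl silyl ether is the weak point under these conditions and would be re-installed if lost. Mild hydrolysis (aqueous AcOH, THF) should give the aldehyde F8, which is in equilibrium with its enol. Acylation with the acid chloride from 7 in pyridine and CH2Cl2 at 0 °C, without strong base, should give 9.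

**Further compounds**

F1 | step 6 | (E)-2-{2-[3-(tert-butyldimethylsilyloxy)-4-methoxyphenyl]ethyl}-6-[2-(triethylsilyloxy)ethenyl]-4H-pyran-4-one | COc1ccc(CCc2cc(=O)cc(/C=C/O[Si](CC)(CC)CC)o2)cc1O[Si](C)(C)C(C)(C)C
F2 | step 6 | racemic all-cis endo cycloadduct, 5,6-carbonate 7-triethylsilyl ether (enantiomer of the target series drawn) | COc1ccc(CCC2=CC(=O)[C@H]3C(O2)=C[C@@H](O[Si](CC)(CC)CC)[C@@H](OC(=O)O5)[C@H]35)cc1O[Si](C)(C)C(C)(C)C
F3 | step 6 | racemic 8-chloro 5,6-carbonate 7-triethylsilyl ether, Cl trans to O7 (enantiomer of the target series drawn) | COc1ccc(CCc2cc(=O)c3c(o2)[C@H](Cl)[C@@H](O[Si](CC)(CC)CC)[C@@H](OC(=O)O5)[C@H]35)cc1O[Si](C)(C)C(C)(C)C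
F4 | step 6 | racemic 8-chloro-7-hydroxy 5,6-carbonate with the aryl silyl ether retained (enantiomer of the target series drawn) | COc1ccc(CCc2cc(=O)c3c(o2)[C@H](Cl)[C@@H](O)[C@@H](OC(=O)O5)[C@H]35)cc1O[Si](C)(C)C(C)(C)C
F5 | step 7 | (5S,6R,7R)-8-unsubstituted pyranone tautomer of 11: 5,6-carbonate 7-[(S)-2-methoxy-2-phenylacetate] of the 5,6,7-trihydroxy-5,6,7,8-tetrahydro-4H-chromen-4-one | COc1ccc(CCc2cc(=O)c3c(o2)C[C@@H](OC(=O)[C@@H](OC)c4ccccc4)[C@@H](OC(=O)O5)[C@H]35)cc1O[Si](C)(C)C(C)(C)C
F6 | step 7 | 4-(tert-butyldimethylsilyloxy)-2H-pyran silyl dienol ether of F5 (C4=C4a and C8a=C8 double bonds) | COc1ccc(CCC2=CC(O[Si](C)(C)C(C)(C)C)=C3C(O2)=C[C@@H](OC(=O)[C@@H](OC)c4ccccc4)[C@@H](OC(=O)O5)[C@H]35)cc1O[Si](C)(C)C(C)(C)C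
F7 | step 5 | (E)-2-[2-(dimethylamino)ethenyl]-6-{2-[3-(tert-butyldimethylsilyloxy)-4-methoxyphenyl]ethyl}-4H-pyran-4-one | COc1ccc(CCc2cc(=O)cc(/C=C/N(C)C)o2)cc1O[Si](C)(C)C(C)(C)C
F8 | step 5 | 2-(6-{2-[3-(tert-butyldimethylsilyloxy)-4-methoxyphenyl]ethyl}-4-oxo-4H-pyran-2-yl)acetaldehyde | COc1ccc(CCc2cc(=O)cc(CC=O)o2)cc1O[Si](C)(C)C(C)(C)C
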